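The constants are assumed; no experiment stands behind them.

Start from the constants: they split every mole of X at a few forks, and those forks make up the ledger.

| setting | epsilon | beta | alpha | eta | gamma |
|---|---|---|---|---|---|
| X | 0.020 M (fed, over 2.5 h) | 0.020 M (fed, over 15 min) | 0.020 M | 0.020 M | 0.020 M |
| Z | 0.0300 M | 0.0300 M | 0.0300 M (in portions, 2, over 2.5 h) | 0.0300 M | 0.0300 M (fed, over 2.5 h) |
| time | 4.0 h | 4.0 h | 4.0 h | 4.0 h | 4.0 h |
| remark | all else is in the flask from the start; the feed brings no volume worth counting | all else is in the flask from the start; the feed brings no volume worth counting | first portion at the start, last at 2.5 h | everything together at the start | all else is in the flask from the start; the feed brings no volume worth counting |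

    X → G (k1 = 0.00988 s⁻¹)
    Z + G → Z.G (k2 = 0.0216 M⁻¹ s⁻¹)
    X → L (k3 = 6.96 × 10⁻⁴ s⁻¹)
    L → J (k4 = 7.63 × 10⁻⁴ s⁻¹)
    L → D (k5 = 3.28 × 10⁻⁴ s⁻¹)
    G ⇌ J (K6 = 0.839, k6 = 4.72 × 10⁻⁴ s⁻¹)
    J → D (k7 = 3.91 × 10⁻⁴ s⁻¹)
    Z.G ⇌ Q (K8 = 1.7, k8 = 2.51 × 10⁻⁴ s⁻¹)

* which flask leads in amount of Z.G, in percent of the X charged ("all alike" within 1.5 percentage points) (epsilon / beta / alpha / eta / gamma / all alike)
* how much Z.G is there at the end, in percent of the X charged: epsilon
* how much Z.G is there at the end, in percent of the X charged: beta
* how much Z.G is there at the end, in percent of the X charged: alpha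
* how much Z.G is there at the end, in percent of the X charged: eta
* how much Z.G is there at the end, in percent of the X charged: gamma

Keep the books on X, the limiting reagent, charged at 0.020 M against 0.0300 M of Z. Enter first what leaves for L: 6.58% of X. Of that L, 30.1% goes straight to D, so write off 1.98% of the X. Book the rest, G and the J made from L, as one account: G and J trade with each other.

Now compare rates at one moment. G goes to J with k6, but 59.0% of J returns to G before it reaches D. The net leak constant of G is therefore 1.94 × 10⁻⁴ s⁻¹, lower than k6. Divide it by k2 to get the even point, 0.00896 M, the cZ at which capture by Z and net leak to D run level. The capture share is then cZ/(cZ + even point).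

Take eta. At the start the share is 77.0%, but capture spends Z, so the comparison drifts. With half the capture done, cZ is about 0.0223 M and the share 71.3%. After the write-off, that books 69.9% of X into Z.G and Q together, and the rest to D.

The last entry divides that pool. At equilibrium Z.G keeps 37.0% of it, with a relaxation half-life of 0.483 h, and the run lasts 8.28 of those. So my figure for eta is 25.9%. Put beta beside it, since its feed of 15 min is short. Put epsilon a little above: its X goes in over 2.5 h, longer than that half-life, and capture runs on after the feed ends, so in epsilon part of the Z.G is still newly formed at 4.0 h and has not relaxed. Put alpha and gamma below, because the net leak half-life of 0.995 h is shorter than the 2.5 h over which their Z arrives.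

The forecast names epsilon, with 28.5% for epsilon, 25.7% for beta, 20% for alpha, 25.5% for eta and 17% for gamma. Its ground is that “starving the flask of Z early (alpha, gamma) loses G to D”. For eta it stands slightly below my figure.

The simulation puts epsilon in the lead at 28.2%, then beta at 26.1%, eta at 26.0%, alpha at 20.1% and gamma at 17.0%. In eta, Z.G and Q together hold 68.5% of X at 4.00 h. Epsilon averaged 0.0252 M of Z over its first 2.5 h, which against the even point 0.00896 M gives a capture share of 73.8%, or 72.3% of X after the write-off. In epsilon at 4.00 h, Z.G and Q hold 67.0%, and G and J a further 3.27%.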